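Grey is the amber charge with 0.240 M of product added at the start, and you want its share at 210 h.

| setting | amber | blue | teal | violet | grey |
|---|---|---|---|---|---|
| substrate | 0.800 M | 0.320 M | 0.800 M | 2.40 M | 0.800 M |
| partner | 0.800 M | 0.320 M | 1.60 M | 0.800 M | 0.800 M |
| free catalyst | 0.00800 M | 0.00800 M | 0.00800 M | 0.00800 M | 0.00800 M |
| product |  |  |  |  | 0.240 M |
| time |  |  |  |  | 210 h |

- amber run (time / h: [product] / M): 8.4: 0.2535; 13: 0.3014; 21: 0.3548; 33: 0.3946; 53: 0.4280; 84: 0.4505; 130: 0.4656; 210: 0.4729
- blue run (time / h: [product] / M): 8.4: 0.0574; 13: 0.0776; 21: 0.1016; 33: 0.1218; 53: 0.1436; 84: 0.1595; 130: 0.1708; 210: 0.1812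
- teal run (time / h: [product] / M): 8.4: 0.4004; 13: 0.4711; 21: 0.5249; 33: 0.5640; 53: 0.5886; 84: 0.6047; 130: 0.6114; 210: 0.6184
- violet run (time / h: [product] / M): 8.4: 0.4864; 13: 0.5415; 21: 0.5918; 33: 0.6273; 53: 0.6525; 84: 0.6658; 130: 0.6794; 210: 0.6813

(scatter of a reading: 0.002 M)

* order of the initial rate in [substrate], near the charge of the amber run, the rate being that where two percent of its substrate are product (one fixed amount of product, the same in the runs compared)
* order of the initial rate in [partner], near the charge of the amber run, the rate being that where two percent of its substrate are product
* product in the grey run at 210 h, as a share of the substrate charged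

- Overall: substrate + partner -> product, with free catalyst as catalyst.
- Constant volume, constant temperature.
- "The second partner" is partner.
- An order is taken over about fifteen percent of the charge, up and down.
- A share of product counts the product that was charged too.

Take what the grey answer hangs on, in turn. Grey's catalyst matches amber's, as do its reagents, so amber's curve can stand in for a rate constant as long as the charged product stays idle. One scatter in amber's last reading is worth 0.250% of the charge. Time matters little too: from 130 h to 210 h amber gained 0.912% of its charge, less than the charged product. What does matter is whether the charged product acts on the flask, or merely adds its 30.0% of the charge to the share.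

Work in logarithms for that. Call substrate charged times hours elapsed, with partner charged equally, the clock 168 M·h; that is where grey stands at 210 h. Amber's charge lies 0.398 decades above blue's, and on a log time axis blue is amber moved by that shift. Amber at 8.4 h made 31.7% of its charge and blue at 21 h made 31.8%; amber at 84 h made 56.3% and blue at 210 h made 56.6%. So amber and blue run on the clock, not on hours, and their overall order reads as two. I do not split that two from curves that begin so far along; I take one for each reagent.

In amber, plot the reciprocal of [product] against reciprocal time: the slope from 8.4 h to 21 h stands to the slope from 84 h to 210 h as 1.07, and the slope from 21 h to 84 h stands to it as 1.14, so the plot reads as nearly straight. I therefore read the stop as reagents used up by second-order steps, not as a balance with product. Grey should then make amber's 0.4729 M on top of its charge, which gives 89.1%.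

The forecast reads the plateaus as an equilibrium and adds “So the catalyst is dying or being inhibited as the run proceeds.” It gives an order of 0.7 in substrate, 0.9 in partner and a grey share of 81.5%, lower than mine.

The simulation gives an order of 1.0 in substrate, 1.0 in partner and a grey share of 89.3%.

    2 free catalyst ⇌ catalyst dimer, settled at all times (1570 M⁻¹)
    catalyst dimer + substrate + partner → product + catalyst dimer (29.34 M⁻² h⁻¹)
    2 partner → lost reagent (0.02304 M⁻¹ h⁻¹)
    2 substrate → homo dimer (0.03708 M⁻¹ h⁻¹)

In grey, from the start to 210 h, the catalyst dimer turned substrate and partner into product while the reagents also paired off to homo dimer and lost reagent, and grey made 0.474 M against amber's reading of 0.4729 M at the same clock of 168 M·h. Blue ran the same steps, and the clock carries over to it: amber's quarter of its charge at 5.47 h puts blue's at 13.7 h, and blue reached it at 13.7 h.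

All runs were generated by integration with constants of no real substance; noise was put on by code.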